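Free enzyme, first complex, loaded enzyme and second complex add up to the enzyme charge at every moment, so each flask is one cycle, and its pace is what we need.

    second complex → free enzyme + target (k1 = 17 s⁻¹)
    starting material + free enzyme ⇌ first complex (K2 = 3.3 M⁻¹, k2 = 250 M⁻¹ s⁻¹)
    second substrate + loaded enzyme ⇌ second complex (K3 = 10 M⁻¹, k3 = 99 M⁻¹ s⁻¹)
    first complex ⇌ loaded enzyme + first product (K4 = 0.19 M, k4 = 22 s⁻¹)
    second substrate + first product ⇌ idle adduct, settled at all times (K5 = 16 M⁻¹)

| flask | starting material | second substrate | free enzyme | time |
|---|---|---|---|---|
| winter | 0.10 M | 0.0900 M | 10 µM | 2.0 h |
| autumn | 0.10 M | 0.140 M | 10 µM | 2.0 h |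

- for first product the idle adduct is counted in
- run time (winter): 2.0 h

- part of the starting material that has reacted at the end, winter
- part of the starting material that has reacted at the end, autumn
- what raising the concentration of second substrate from its lowest to its highest value here does to the part of the starting material that has reacted (changes below 5 percentage points count as none) (it rises / it falls / no change)

The bench rule keeps the starting rate. We hold both complexes steady. Free enzyme then takes starting material with 56.3 M⁻¹ s⁻¹, loaded enzyme goes forward on second substrate with 62.6 M⁻¹ s⁻¹, and it goes back on first product with 89.7 M⁻¹ s⁻¹. In winter the rule gives 0.101 M h⁻¹, which is 1.01 h⁻¹ of the starting material charge. Kept up, that pace would use winter's second substrate charge in 0.888 h. Autumn starts at 0.123 M h⁻¹, which is 1.23 h⁻¹ of the starting material charge.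

The rule fails through product inhibition. Its border is the break-even ratio 1.43, the free second substrate needed per free first product for loaded enzyme to go forward as often as back.

We test both flasks at part reacted 0.5, in fractions of the charge. Second substrate not yet used is 0.400 in winter and 0.900 in autumn. The idle adduct takes equally from it and from first product. Our first round gives 0.131 and 0.222. Putting those back gives 0.142 and 0.247. Free second substrate per free first product is then 0.721 in winter, below break-even, and 2.58 in autumn, above it.

The rates there are 0.0214 M h⁻¹ in winter and 0.0451 M h⁻¹ in autumn. Letting the rate fall exponentially up to that mark, winter arrives after 1.19 h and autumn after 0.699 h, earlier than winter. Winter should therefore end between 0.5 and 0.674. Autumn's lead is worth about 10.4% of the charge at winter's rate, so we expect a rise.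

The forecast gave 60.6%, 76.7% and it rises, because "More second substrate keeps the loaded enzyme moving forward". The simulation gives 60.7% for winter and 76.6% for autumn, so the part reacted goes this way with more second substrate: it rises, by 16 percentage points.

At the end, free second substrate per free first product stands at 0.346 in winter and 0.731 in autumn, both under the break-even 1.43. The forward share, one over one plus break-even divided by that ratio, is 0.195 in winter and 0.338 in autumn. The neighbour of autumn charged with 0.035 M of second substrate ends at 0.107, a forward share of 0.0696. That neighbour reached 30.4% reacted, with loaded enzyme at 53.0% of the enzyme charge.

(The numbers were set for the occasion, and the outcome is calculated.)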